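The 3 questions on this flask ask for one decision before the run: change the charge of L, or leave it.

| flask | Z | L | remark | time |
|---|---|---|---|---|
| east | 0.20 M | 0.60 M | run made earlier |  |
| north-east | 0.45 M | 0.60 M | run made earlier |  |
| flask | 0.30 M | 0.600 M |  | 30 min |

| run | time / min | Q / % | Z / % |
|---|---|---|---|
| east | 3.00 | 61.0 | 35.3 |
| east | 5.00 | 71.6 | 17.7 |
| east | 8.00 | 78.6 | 7.4 |
| east | 12.0 | 79.9 | 0.1 |
| east | 20.0 | 73.7 | 0 |
| east | 40.0 | 62.9 | 0 |
| north-east | 3.00 | 52.9 | 39.7 |
| north-east | 5.00 | 61.9 | 23.5 |
| north-east | 8.00 | 65.6 | 12.1 |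
| north-east | 12.0 | 66.1 | 6.2 |
| north-east | 20.0 | 66.8 | 0 |
| north-east | 40.0 | 62.1 | 1.9 |

(each reading ± 1 percentage point)

- what was read earlier has a scatter of 1 percentage point, one standard deviation

* equivalents of L to Z, everything else as given, that leave most Q at 30 min
* the amount of Q then, in percent of the Z charged
* the amount of Q with the amounts as given

After Z has fallen to 0.1 % at 12.0 min in the east run, Q declines slowly, and that tail can be counted in half-lives. Between the last two readings, each run gives a half-life of Q:

east: 87.5 min, with L minus Z as charged 0.400 M
north-east: 190 min, with 0.150 M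

The tail is slower in the north-east run, where less L is spare, so this reckoning reads it as a pseudo-first-order decay. Define τ, the tail half-life of Q, as inversely proportional to spare L. Scaling from the east run, and placing the peak by Z between the two runs' highest readings, gives for this flask:

τ = 117 min
peak: 74.7 % at 15.2 min
Q at 30 min: 68.4 %

One more equivalent of L costs about 6 percentage points in the tail. The peaks of the two runs suggest a gain of about 7.9 points. The two figures lie close together, and a line drawn across two such distant runs is a rough measure, so this reckoning leaves L at 2.00 equivalents and expects a best little above 68.4 %.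

The forecast differs from this reckoning: it gave 70 % as charged and 71 % at 1.8 equiv, and says of that optimum “it is very flat”.

The flask gives 68.3 % as charged and 69.1 % at 1.72 equiv.

    Z + L → Q + G (k = 0.755 L mol⁻¹ min⁻¹)
    L ⇌ E (K = 0.161, k = 2.19 min⁻¹)
    Z + Q → J (k = 0.167 L mol⁻¹ min⁻¹)
    L + Q → D + G (k = 0.0296 L mol⁻¹ min⁻¹)

At 30.0 min this flask makes Q at 0.0232 of the rate at which Q is used, and Q's half-life by L + Q → D + G, 99 min, is long against the 30 min of the run. From 75.1 % at 15.0 min to 68.3 % at 30.0 min, Q falls with a half-life of 110 min, beside τ of 117 min.

The same flask read at 80 min has 0.427 of τ more tail, so τ gives 50.8 %. The computed Q there is 50.1 %.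

(All runs stem from a simulated flask for substances that don't exist, and the scatter is random.)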